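**Plan**

- Cuts: after the O-acetyl and O-silyl changes, the 14-membered ring is opened at C1–C14. The lactone is cut at C1=C15 (metathesis) and O–C16 (ester). The chain is cut at C2–C3, C5–C6, C6–C7, C9–C10 and C10–C11 (carbonyl additions and formylations) and at the three C–CH3 bonds (alkyne carboalumination).
- Enabling feature: C14(O)–C1(H)–C15(=C17H2)–C16(=O)–O–C2 is a homoallylic alcohol held inside the α-methylene γ-lactone that is fused at C1/C2 to the 14-membered carbocycle. This is the product pattern of γ-attack (SE2') of a 3-(stannylmethyl)butenolide on a C14 aldehyde.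
- Forward: the C14→C3 chain grows linearly from 3-butyn-1-ol by carboalumination–iodination, formylation and propargylation (two rounds) and a third carboalumination. C2 and C1 come from an ynal. The five-membered lactone is closed first, the 14-membered ring second.
- Stereochemistry: C10 and C6 come from (S)-TRIP-catalysed propargylboration, C2 from Noyori transfer hydrogenation of an enynone, and C1 and C14 are relayed from C2 in the ring closure (trans lactone, syn C1/C14). The three E-alkenes come from syn-carboalumination.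

Key step: step 21

Remark: cembrane numbering is used (C1 = lactone CH bearing C15, C2 = lactone OCH, C3–C14 around the ring, C16 = lactone C=O, C17 = exocyclic CH2). The facial sense of the catalysts in steps 4, 8 and 13 is assigned by analogy with their behaviour towards aryl, alkenyl and alkyl analogues.

**Route**

Step 1
Reactants: 1 3-butyn-1-ol
Product: 2 4-(4-methoxybenzyloxy)but-1-yne
Conditions: NaH (1.2 equiv), 4-methoxybenzyl chloride (1.1 equiv), Bu4NI (5 mol %), THF, 0 → 23 °C
Reagents that add atoms: 4-methoxybenzyl chloride COc1ccc(CCl)cc1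
Why: Williamson etherification of the primary alkoxide gives a PMB ether that tolerates the organoaluminium and organolithium steps and can later be removed oxidatively beside silyl ethers.

Step 2
Reactants: 2 4-(4-methoxybenzyloxy)but-1-yne
Product: 4 (E)-1-iodo-4-(4-methoxybenzyloxy)-2-methylbut-1-ene, via alkenyldimethylalane 3 (not isolated)
Conditions: AlMe3 (2.5 equiv), Cp2ZrCl2 (0.25 equiv), CH2Cl2, 0 → 23 °C; then I2 (1.3 equiv), THF, −30 → 0 °C
Reagents that add atoms: trimethylaluminium C[Al](C)C; iodine II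
Why: Zirconium-catalysed syn-carboalumination (Negishi carboalumination) places methyl on the internal and aluminium on the terminal alkyne carbon, and iodinolysis with retention should give the E iodide that fixes the C11=C12 geometry.

Step 3
Reactants: 4 (E)-1-iodo-4-(4-methoxybenzyloxy)-2-methylbut-1-ene
Product: 7 (E)-5-(4-methoxybenzyloxy)-3-methylpent-2-enal, via alkenyllithium 5 (not isolated), via lithium hemiaminal alkoxide 6 (not isolated)
Conditions: t-BuLi (2.1 equiv), Et2O, −78 °C; DMF (3 equiv), −78 → 0 °C; H2O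
Reagents that add atoms: N,N-dimethylformamide CN(C)C=O
Why: Iodine–lithium exchange proceeds with retention of the alkene geometry and the alkenyllithium is formylated by DMF (Bouveault formylation) to the E enal.

Step 4
Reactants: 7 (E)-5-(4-methoxybenzyloxy)-3-methylpent-2-enal; 8 allenylboronic acid pinacol ester
Product: 10 (S,E)-8-(4-methoxybenzyloxy)-6-methyloct-5-en-1-yn-4-ol, via pinacol borate ester 9 (not isolated)
Conditions: 8 (1.5 equiv), (S)-TRIP [(S)-3,3'-bis(2,4,6-triisopropylphenyl)-1,1'-binaphthyl-2,2'-diyl hydrogen phosphate] (10 mol %), 4 Å MS, toluene, −20 °C; H2O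
Reagents that add atoms: none
Why: In this chiral phosphoric acid-catalysed propargylboration the acid binds the boronate oxygen and the formyl hydrogen in a six-membered chair SE2' transition state, and the (S)-acid is expected to deliver the propargyl group to the Si face of the enal, which sets C10 as S.

Step 5
Reactants: 10 (S,E)-8-(4-methoxybenzyloxy)-6-methyloct-5-en-1-yn-4-ol
Product: 11 (S,E)-8-(4-methoxybenzyloxy)-6-methyl-4-(triethylsilyloxy)oct-5-en-1-yne
Conditions: Et3SiCl (1.2 equiv), imidazole (2 equiv), CH2Cl2, 0 °C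
Reagents that add atoms: chlorotriethylsilane CC[Si](Cl)(CC)CC
Why: Silylation of the secondary alcohol gives a triethylsilyl ether that survives the organometallic steps and is the one silyl group that mild acid later removes beside the tert-butyldimethylsilyl ether.

Step 6
Reactants: 11 (S,E)-8-(4-methoxybenzyloxy)-6-methyl-4-(triethylsilyloxy)oct-5-en-1-yne
Product: 13 (S,1E,5E)-1-iodo-8-(4-methoxybenzyloxy)-2,6-dimethyl-4-(triethylsilyloxy)octa-1,5-diene, via alkenyldimethylalane 12 (not isolated)
Conditions: AlMe3 (2.5 equiv), Cp2ZrCl2 (0.25 equiv), CH2Cl2, 0 → 23 °C; then I2 (1.3 equiv), THF, −30 → 0 °C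
Reagents that add atoms: trimethylaluminium C[Al](C)C; iodine II
Why: Negishi carboalumination–iodination of the terminal alkyne, to which the trisubstituted alkene and the ethers are inert, should set C7=C8 as E.

Step 7
Reactants: 13 (S,1E,5E)-1-iodo-8-(4-methoxybenzyloxy)-2,6-dimethyl-4-(triethylsilyloxy)octa-1,5-diene
Product: 16 (S,2E,6E)-9-(4-methoxybenzyloxy)-3,7-dimethyl-5-(triethylsilyloxy)nona-2,6-dienal, via alkenyllithium 14 (not isolated), via lithium hemiaminal alkoxide 15 (not isolated)
Conditions: t-BuLi (2.1 equiv), Et2O, −78 °C; DMF (3 equiv), −78 → 0 °C; H2O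
Reagents that add atoms: N,N-dimethylformamide CN(C)C=O
Why: Iodine–lithium exchange with retention followed by Bouveault formylation gives the next E enal, the silyl ether lying too far from the carbanion for elimination.

Step 8
Reactants: 16 (S,2E,6E)-9-(4-methoxybenzyloxy)-3,7-dimethyl-5-(triethylsilyloxy)nona-2,6-dienal; 8 allenylboronic acid pinacol ester
Product: 18 (4S,8S,5E,9E)-12-(4-methoxybenzyloxy)-6,10-dimethyl-8-(triethylsilyloxy)dodeca-5,9-dien-1-yn-4-ol, via pinacol borate ester 17 (not isolated)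
Conditions: 8 (1.5 equiv), (S)-TRIP (10 mol %), 4 Å MS, toluene, −20 °C; H2O
Reagents that add atoms: none
Why: The same phosphoric acid-catalysed propargylboration should set C6 as S under catalyst control, since the C10 centre is five atoms from the carbonyl and should not interfere.

Step 9
Reactants: 18 (4S,8S,5E,9E)-12-(4-methoxybenzyloxy)-6,10-dimethyl-8-(triethylsilyloxy)dodeca-5,9-dien-1-yn-4-ol
Product: 19 (4S,8S,5E,9E)-4-(tert-butyldimethylsilyloxy)-12-(4-methoxybenzyloxy)-6,10-dimethyl-8-(triethylsilyloxy)dodeca-5,9-dien-1-yne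
Conditions: t-BuMe2SiCl (1.5 equiv), imidazole (3 equiv), DMF, 23 °C
Reagents that add atoms: tert-butyldimethylsilyl chloride CC(C)(C)[Si](C)(C)Cl
Why: Silylation masks the C6 hydroxyl with the group that is kept until the last step.

Step 10
Reactants: 19 (4S,8S,5E,9E)-4-(tert-butyldimethylsilyloxy)-12-(4-methoxybenzyloxy)-6,10-dimethyl-8-(triethylsilyloxy)dodeca-5,9-dien-1-yne
Product: 21 (4S,8S,1E,5E,9E)-4-(tert-butyldimethylsilyloxy)-1-iodo-12-(4-methoxybenzyloxy)-2,6,10-trimethyl-8-(triethylsilyloxy)dodeca-1,5,9-triene, via alkenyldimethylalane 20 (not isolated)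
Conditions: AlMe3 (2.5 equiv), Cp2ZrCl2 (0.25 equiv), CH2Cl2, 0 → 23 °C; then I2 (1.3 equiv), THF, −30 → 0 °C
Reagents that add atoms: trimethylaluminium C[Al](C)C; iodine II
Why: A third Negishi carboalumination–iodination should set C3=C4 as E and leave iodine on C3.

Step 11
Reactants: 21 (4S,8S,1E,5E,9E)-4-(tert-butyldimethylsilyloxy)-1-iodo-12-(4-methoxybenzyloxy)-2,6,10-trimethyl-8-(triethylsilyloxy)dodeca-1,5,9-triene; 22 3-(trimethylsilyl)propynal
Product: 24 C2-epimeric enynol (cembrane numbering: C1 bears the trimethylsilylethynyl carbon; C2 OH; C6 OTBS; C10 OTES; C14 OPMB; 3E,7E,11E; 6S,10S), via alkenyllithium 23 (not isolated)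
Conditions: t-BuLi (2.1 equiv), Et2O, −78 °C; then 22 (1.3 equiv), −78 °C; H2O
Reagents that add atoms: none
Why: Iodine–lithium exchange with retention and 1,2-addition of the alkenyllithium to the ynal forms C2–C3, and the uncontrolled carbinol centre is erased in the next step.

Step 12
Reactants: 24 C2-epimeric enynol
Product: 25 cross-conjugated enynone (C2 ketone; C6 OTBS; C10 OTES; C14 OPMB; 6S,10S)
Conditions: MnO2 (20 equiv), CH2Cl2, 23 °C
Reagents that add atoms: none
Why: MnO2 oxidises the doubly activated (allylic and propargylic) alcohol selectively and leaves ethers and alkenes untouched.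

Step 13
Reactants: 25 cross-conjugated enynone
Product: 26 (2S,6S,10S)-propargylic alcohol (C1 alkyne carrying SiMe3; C2 OH)
Conditions: Ru[(S,S)-TsDPEN](p-cymene) (2 mol %, amido complex preformed from RuCl[(S,S)-TsDPEN](p-cymene) and KOH), i-PrOH, 23 °C
Reagents that add atoms: none
Why: In this Noyori asymmetric transfer hydrogenation the ynone carbonyl accepts hydride through the metal–ligand bifunctional transition state with the alkynyl group in the place taken by aryl groups, so the (S,S)-catalyst should give the S carbinol at C2, as it does with alkyl alkynyl ketones.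

Step 14
Reactants: 26 (2S,6S,10S)-propargylic alcohol
Product: 27 (2S,6S,10S)-terminal alkynyl carbinol
Conditions: K2CO3 (0.3 equiv), MeOH, 0 → 23 °C
Reagents that add atoms: none
Why: Base-catalysed methanolysis cleaves the alkynyl C–Si bond, and the two silyl ethers are stable to these conditions.

Step 15
Reactants: 27 (2S,6S,10S)-terminal alkynyl carbinol
Product: 28 (2R,6S,10S)-dienol (C1 vinyl; C2 OH; unchanged spatial arrangement at C2)
Conditions: H2 (1 atm), Pd/CaCO3 poisoned with Pb(OAc)2 (Lindlar catalyst), quinoline, EtOAc, 23 °C, stopped after one equivalent of H2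
Reagents that add atoms: none
Why: Lindlar semihydrogenation should stop at the terminal alkene without reducing the trisubstituted alkenes or the benzylic ether, and the descriptor at C2 changes only because the ranking of its substituents changes.

Step 16
Reactants: 28 (2R,6S,10S)-dienol; 29 2-(bromomethyl)acrylic acid
Product: 30 (2R,6S,10S)-dienyl 2-(bromomethyl)acrylate
Conditions: 29 (1.5 equiv), DCC (1.6 equiv), DMAP (5 mol %), CH2Cl2, −20 → 0 °C
Reagents that add atoms: none
Why: Steglich esterification acylates the oxygen without touching the C2–O bond, so C2 keeps its configuration.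

Step 17
Reactants: 30 (2R,6S,10S)-dienyl 2-(bromomethyl)acrylate
Product: 31 (2S,6S,10S)-3-(bromomethyl)butenolide with C14 OPMB (C15 carries CH2Br; C1=C15 in the ring)
Conditions: second-generation Grubbs catalyst (10 mol %), CH2Cl2 (0.005 M), 40 °C
Reagents that add atoms: none
Why: In this ring-closing metathesis the ruthenium alkylidene forms at the terminal vinyl group and closes onto the 1,1-disubstituted acrylate alkene to give the five-membered butenolide with loss of ethylene, the trisubstituted chain alkenes being too hindered to compete.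

Step 18
Reactants: 31 (2S,6S,10S)-3-(bromomethyl)butenolide with C14 OPMB
Product: 32 (2S,6S,10S)-3-(bromomethyl)butenolide C14 alcohol
Conditions: DDQ (1.3 equiv), CH2Cl2/pH 7 phosphate buffer (10:1), 0 °C
Reagents that add atoms: none
Why: DDQ cleaves the PMB ether oxidatively through the benzylic oxocarbenium ion, and this is done before tin is introduced because allylstannanes are oxidised by DDQ.

Step 19
Reactants: 32 (2S,6S,10S)-3-(bromomethyl)butenolide C14 alcohol
Product: 33 (2S,6S,10S)-3-(tributylstannylmethyl)butenolide C14 alcohol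
Conditions: (Bu3Sn)2 (1.5 equiv), Pd2(dba)3 (2.5 mol %), THF, 0 → 23 °C
Reagents that add atoms: hexabutylditin CCCC[Sn](CCCC)(CCCC)[Sn](CCCC)(CCCC)CCCC
Why: Palladium-catalysed allylic stannylation, known for allylic halides and 2-(acyloxymethyl)acrylates, proceeds by oxidative addition of the C–Br bond to zerovalent palladium, transmetalation with the distannane and reductive elimination at the unhindered CH2 terminus, which keeps the alkene conjugated in the ring.

Step 20
Reactants: 33 (2S,6S,10S)-3-(tributylstannylmethyl)butenolide C14 alcohol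
Product: 34 seco (2S,6S,10S)-3-(tributylstannylmethyl)butenolide C14 aldehyde (C6 OTBS; C10 OTES)
Conditions: Dess–Martin periodinane (1.5 equiv), NaHCO3 (5 equiv), CH2Cl2, 0 °C; filtered and used at once
Reagents that add atoms: none
Why: Dess–Martin oxidation under bicarbonate buffer should give the β,γ-unsaturated aldehyde without the acid that would protodestannylate the allylstannane or move the C11=C12 bond into conjugation.

Step 21
Reactants: 34 seco (2S,6S,10S)-3-(tributylstannylmethyl)butenolide C14 aldehyde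
Product: 35 (1S,2S,6S,10S,14S)-macrocyclic α-methylene lactone with free C14 OH (C6 OTBS; C10 OTES)
Conditions: BF3·OEt2 (2.5 equiv), CH2Cl2 (0.001 M in 34), −78 °C; aq. NaHCO3
Reagents that add atoms: none
Why: BF3 activates the C14 aldehyde and the electron-poor allylstannane attacks through its γ-carbon C1 anti to the C–Sn bond (SE2'), so that C1–C14 forms, the C1=C15 bond moves to C15=C17 and tin leaves as Bu3SnF; the closest known reactions are the Lewis-acid-promoted additions of 2-(stannylmethyl)acrylates to aldehydes and the intramolecular allylstannane–aldehyde closures of 14-membered carbocycles. The 14-membered ring closes by intramolecular carbonyl allylation with C1 as nucleophilic and C14 as electrophilic terminus, the tether C2–C13 lying outside the reacting array, and high dilution suppresses oligomers. C1 is controlled by C2: the aldehyde should reach C1 on the butenolide face opposite to the C2–C3 bond, which keeps C3 and C14 trans on the lactone and the C3–C2–C1–C14 torsion large, whereas the cis mode would force a nearly eclipsed torsion into the forming ring. C14 is controlled by the open antiperiplanar transition state, in which C13 of the aldehyde lies anti to C2 across the forming bond, and this should give the syn C1/C14 relation. The step needs the aldehyde to react before it conjugates and the two silyl ethers to survive, which the low temperature, the freshly made aldehyde and the buffered quench are meant to secure.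

Step 22
Reactants: 35 (1S,2S,6S,10S,14S)-macrocyclic α-methylene lactone with free C14 OH
Product: 36 (1S,2S,6S,10S,14S)-C10,C14-diol with C6 OTBS
Conditions: PPTS (0.3 equiv), MeOH/CH2Cl2 (1:1), 0 °C
Reagents that add atoms: none
Why: Acid-catalysed methanolysis cleaves the secondary triethylsilyl ether much faster than the tert-butyldimethylsilyl ether.

Step 23
Reactants: 36 (1S,2S,6S,10S,14S)-C10,C14-diol with C6 OTBS
Product: 37 (1S,2S,6S,10S,14S)-C10,C14-diacetate with C6 OTBS
Conditions: Ac2O (6 equiv), pyridine, DMAP (10 mol %), CH2Cl2, 0 → 23 °C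
Reagents that add atoms: acetic anhydride CC(=O)OC(C)=O
Why: DMAP-catalysed acylation should acetylate both secondary alcohols while C6 stays masked.

Step 24
Reactants: 37 (1S,2S,6S,10S,14S)-C10,C14-diacetate with C6 OTBS
Product: 38 CNP0418981.1, the (1S,2S,6S,10S,14S)-10,14-diacetoxy-6-hydroxy α-methylene lactone
Conditions: HF·pyridine, pyridine, THF, 0 → 23 °C
Reagents that add atoms: none
Why: Fluoride-mediated desilylation under buffered acidic conditions should free the C6 hydroxyl and spare the acetates and the α-methylene lactone.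

**Compound list**

1 | 3-butyn-1-ol | C#CCCO | starting material
2 | 4-(4-methoxybenzyloxy)but-1-yne | COc1ccc(COCCC#C)cc1 | intermediate
3 | (E)-alkenyldimethylalane from 2 | C[Al](C)/C=C(\C)CCOCc1ccc(OC)cc1 | intermediate
4 | (E)-1-iodo-4-(4-methoxybenzyloxy)-2-methylbut-1-ene | I/C=C(\C)CCOCc1ccc(OC)cc1 | intermediate
5 | (E)-alkenyllithium from 4 | [Li]/C=C(\C)CCOCc1ccc(OC)cc1 | intermediate
6 | lithium hemiaminal alkoxide (DMF adduct of 5) | [Li]OC(N(C)C)/C=C(\C)CCOCc1ccc(OC)cc1 | intermediate
7 | (E)-5-(4-methoxybenzyloxy)-3-methylpent-2-enal | O=C/C=C(\C)CCOCc1ccc(OC)cc1 | intermediate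
8 | allenylboronic acid pinacol ester | C=C=CB1OC(C)(C)C(C)(C)O1 | starting material
9 | pinacol borate ester of 10 | C#CC[C@H](OB1OC(C)(C)C(C)(C)O1)/C=C(\C)CCOCc1ccc(OC)cc1 | intermediate
10 | (S,E)-8-(4-methoxybenzyloxy)-6-methyloct-5-en-1-yn-4-ol | C#CC[C@H](O)/C=C(\C)CCOCc1ccc(OC)cc1 | intermediate
11 | (S,E)-8-(4-methoxybenzyloxy)-6-methyl-4-(triethylsilyloxy)oct-5-en-1-yne | C#CC[C@H](O[Si](CC)(CC)CC)/C=C(\C)CCOCc1ccc(OC)cc1 | intermediate
12 | alkenyldimethylalane from 11 | C[Al](C)/C=C(\C)C[C@H](O[Si](CC)(CC)CC)/C=C(\C)CCOCc1ccc(OC)cc1 | intermediate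
13 | (S,1E,5E)-1-iodo-8-(4-methoxybenzyloxy)-2,6-dimethyl-4-(triethylsilyloxy)octa-1,5-diene | I/C=C(\C)C[C@H](O[Si](CC)(CC)CC)/C=C(\C)CCOCc1ccc(OC)cc1 | intermediate
14 | alkenyllithium from 13 | [Li]/C=C(\C)C[C@H](O[Si](CC)(CC)CC)/C=C(\C)CCOCc1ccc(OC)cc1 | intermediate
15 | lithium hemiaminal alkoxide (DMF adduct of 14) | [Li]OC(N(C)C)/C=C(\C)C[C@H](O[Si](CC)(CC)CC)/C=C(\C)CCOCc1ccc(OC)cc1 | intermediate
16 | (S,2E,6E)-9-(4-methoxybenzyloxy)-3,7-dimethyl-5-(triethylsilyloxy)nona-2,6-dienal | O=C/C=C(\C)C[C@H](O[Si](CC)(CC)CC)/C=C(\C)CCOCc1ccc(OC)cc1 | intermediate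
17 | pinacol borate ester of 18 | C#CC[C@H](OB1OC(C)(C)C(C)(C)O1)/C=C(\C)C[C@H](O[Si](CC)(CC)CC)/C=C(\C)CCOCc1ccc(OC)cc1 | intermediate
18 | (4S,8S,5E,9E)-12-(4-methoxybenzyloxy)-6,10-dimethyl-8-(triethylsilyloxy)dodeca-5,9-dien-1-yn-4-ol | C#CC[C@H](O)/C=C(\C)C[C@H](O[Si](CC)(CC)CC)/C=C(\C)CCOCc1ccc(OC)cc1 | intermediate
19 | (4S,8S,5E,9E)-4-(tert-butyldimethylsilyloxy)-12-(4-methoxybenzyloxy)-6,10-dimethyl-8-(triethylsilyloxy)dodeca-5,9-dien-1-yne | C#CC[C@H](O[Si](C)(C)C(C)(C)C)/C=C(\C)C[C@H](O[Si](CC)(CC)CC)/C=C(\C)CCOCc1ccc(OC)cc1 | intermediate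
20 | alkenyldimethylalane from 19 | C[Al](C)/C=C(\C)C[C@H](O[Si](C)(C)C(C)(C)C)/C=C(\C)C[C@H](O[Si](CC)(CC)CC)/C=C(\C)CCOCc1ccc(OC)cc1 | intermediate
21 | (4S,8S,1E,5E,9E)-4-(tert-butyldimethylsilyloxy)-1-iodo-12-(4-methoxybenzyloxy)-2,6,10-trimethyl-8-(triethylsilyloxy)dodeca-1,5,9-triene | I/C=C(\C)C[C@H](O[Si](C)(C)C(C)(C)C)/C=C(\C)C[C@H](O[Si](CC)(CC)CC)/C=C(\C)CCOCc1ccc(OC)cc1 | intermediate
22 | 3-(trimethylsilyl)propynal | C[Si](C)(C)C#CC=O | starting material
23 | alkenyllithium from 21 | [Li]/C=C(\C)C[C@H](O[Si](C)(C)C(C)(C)C)/C=C(\C)C[C@H](O[Si](CC)(CC)CC)/C=C(\C)CCOCc1ccc(OC)cc1 | intermediate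
24 | C2-epimeric enynol (C2 OH; C6 OTBS; C10 OTES; C14 OPMB; 6S,10S) | C[Si](C)(C)C#CC(O)/C=C(\C)C[C@H](O[Si](C)(C)C(C)(C)C)/C=C(\C)C[C@H](O[Si](CC)(CC)CC)/C=C(\C)CCOCc1ccc(OC)cc1 | intermediate
25 | cross-conjugated enynone (C2 ketone; 6S,10S) | C[Si](C)(C)C#CC(=O)/C=C(\C)C[C@H](O[Si](C)(C)C(C)(C)C)/C=C(\C)C[C@H](O[Si](CC)(CC)CC)/C=C(\C)CCOCc1ccc(OC)cc1 | intermediate
26 | (2S,6S,10S)-propargylic alcohol with C-SiMe3 | C[Si](C)(C)C#C[C@@H](O)/C=C(\C)C[C@H](O[Si](C)(C)C(C)(C)C)/C=C(\C)C[C@H](O[Si](CC)(CC)CC)/C=C(\C)CCOCc1ccc(OC)cc1 | intermediate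
27 | (2S,6S,10S)-terminal alkynyl carbinol | C#C[C@@H](O)/C=C(\C)C[C@H](O[Si](C)(C)C(C)(C)C)/C=C(\C)C[C@H](O[Si](CC)(CC)CC)/C=C(\C)CCOCc1ccc(OC)cc1 | intermediate
28 | (2R,6S,10S)-dienol | C=C[C@@H](O)/C=C(\C)C[C@H](O[Si](C)(C)C(C)(C)C)/C=C(\C)C[C@H](O[Si](CC)(CC)CC)/C=C(\C)CCOCc1ccc(OC)cc1 | intermediate
29 | 2-(bromomethyl)acrylic acid | C=C(CBr)C(=O)O | starting material
30 | (2R,6S,10S)-dienyl 2-(bromomethyl)acrylate | C=C[C@@H](OC(=O)C(=C)CBr)/C=C(\C)C[C@H](O[Si](C)(C)C(C)(C)C)/C=C(\C)C[C@H](O[Si](CC)(CC)CC)/C=C(\C)CCOCc1ccc(OC)cc1 | intermediate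
31 | (2S,6S,10S)-3-(bromomethyl)butenolide with C14 OPMB | BrCC1=C[C@@H](OC1=O)/C=C(\C)C[C@H](O[Si](C)(C)C(C)(C)C)/C=C(\C)C[C@H](O[Si](CC)(CC)CC)/C=C(\C)CCOCc1ccc(OC)cc1 | intermediate
32 | (2S,6S,10S)-3-(bromomethyl)butenolide C14 alcohol | BrCC1=C[C@@H](OC1=O)/C=C(\C)C[C@H](O[Si](C)(C)C(C)(C)C)/C=C(\C)C[C@H](O[Si](CC)(CC)CC)/C=C(\C)CCO | intermediate
33 | (2S,6S,10S)-3-(tributylstannylmethyl)butenolide C14 alcohol | CCCC[Sn](CCCC)(CCCC)CC1=C[C@@H](OC1=O)/C=C(\C)C[C@H](O[Si](C)(C)C(C)(C)C)/C=C(\C)C[C@H](O[Si](CC)(CC)CC)/C=C(\C)CCO | intermediate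
34 | seco (2S,6S,10S)-3-(tributylstannylmethyl)butenolide C14 aldehyde | CCCC[Sn](CCCC)(CCCC)CC1=C[C@@H](OC1=O)/C=C(\C)C[C@H](O[Si](C)(C)C(C)(C)C)/C=C(\C)C[C@H](O[Si](CC)(CC)CC)/C=C(\C)CC=O | intermediate
35 | (1S,2S,6S,10S,14S)-macrocyclic α-methylene lactone with free C14 OH, C6 OTBS, C10 OTES | C=C1C(=O)O[C@H]2/C=C(\C)C[C@H](O[Si](C)(C)C(C)(C)C)/C=C(\C)C[C@H](O[Si](CC)(CC)CC)/C=C(\C)C[C@H](O)[C@H]12 | intermediate
36 | (1S,2S,6S,10S,14S)-C10,C14-diol with C6 OTBS | C=C1C(=O)O[C@H]2/C=C(\C)C[C@H](O[Si](C)(C)C(C)(C)C)/C=C(\C)C[C@H](O)/C=C(\C)C[C@H](O)[C@H]12 | intermediate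
37 | (1S,2S,6S,10S,14S)-C10,C14-diacetate with C6 OTBS | C=C1C(=O)O[C@H]2/C=C(\C)C[C@H](O[Si](C)(C)C(C)(C)C)/C=C(\C)C[C@H](OC(C)=O)/C=C(\C)C[C@H](OC(C)=O)[C@H]12 | intermediate
38 | CNP0418981.1 | C=C1C(=O)O[C@H]2/C=C(\C)C[C@H](O)/C=C(\C)C[C@H](OC(C)=O)/C=C(\C)C[C@H](OC(C)=O)[C@H]12 | target

**Step count**

Total step count: 24. Longest linear sequence: 24 steps (1 → 38); compounds 8, 22 and 29 are bought.

**Steps most likely to fail**

Step 21. The open transition state may show poor facial or simple diastereoselectivity, BF3 may move the C11=C12 bond into conjugation with the aldehyde, and oligomers may form. The fallback sets out from 32 and returns at 37; it changes the metal and the transition state. Compound 32 is oxidised (Dess–Martin periodinane, NaHCO3) to the bromo aldehyde F1. CrCl2 in THF at high dilution (Nozaki–Hiyama allylation, neutral medium) then closes C1–C14 through a closed chair. Because the allylchromium is held in the ring with C2 trans to the CH2–Cr group, this chair is expected to give the anti adduct, the C14-epimeric macrocycle F2. Mitsunobu esterification with acetic acid (PPh3, DIAD) inverts C14 and installs its acetate, giving the C14 acetate F3. PPTS in MeOH removes the triethylsilyl group to give the C10 alcohol F4, and Ac2O/pyridine converts this into 37.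

Step 19. Tin may be delivered to the ring terminus C1 of the allylpalladium intermediate, zerovalent palladium may ionise the doubly allylic lactone C2–O bond, and the product may couple with unreacted bromide. The fallback sets out from 30 and returns at 33; it introduces tin before the lactone exists. DDQ removes the PMB group of 30 to give the hydroxy bromo ester F5. A stannylcuprate (Bu3SnLi, CuBr·SMe2, THF, −78 °C) substitutes the bromide of the acyclic 2-(bromomethyl)acrylate, where direct and allylic substitution give the same product, the 2-(tributylstannylmethyl)acrylate F6. Ring-closing metathesis with the second-generation Grubbs catalyst then gives 33.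

Step 13. The catalyst may discriminate poorly between the alkynyl and the alkenyl group of the enynone, which would give C2 epimers. The fallback sets out from 21 and returns at 26; it sets C2 by carbon–carbon bond formation and not by reduction. Iodide 21 is lithiated and formylated (t-BuLi, then DMF) to the C2 enal F7. A Zn-ProPhenol-catalysed addition of trimethylsilylacetylene (Me2Zn, toluene), with the ligand enantiomer that directs the alkynylzinc to the Re face of the aldehyde, gives 26.

**Further compounds**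

F1 | step 21 | (2S,6S,10S)-3-(bromomethyl)butenolide C14 aldehyde | BrCC1=C[C@@H](OC1=O)/C=C(\C)C[C@H](O[Si](C)(C)C(C)(C)C)/C=C(\C)C[C@H](O[Si](CC)(CC)CC)/C=C(\C)CC=O
F2 | step 21 | (1S,2S,6S,10S,14R)-macrocyclic α-methylene lactone, C14 epimer of 35 | C=C1C(=O)O[C@H]2/C=C(\C)C[C@H](O[Si](C)(C)C(C)(C)C)/C=C(\C)C[C@H](O[Si](CC)(CC)CC)/C=C(\C)C[C@@H](O)[C@H]12
F3 | step 21 | (1S,2S,6S,10S,14S)-C14 acetate with C6 OTBS and C10 OTES | C=C1C(=O)O[C@H]2/C=C(\C)C[C@H](O[Si](C)(C)C(C)(C)C)/C=C(\C)C[C@H](O[Si](CC)(CC)CC)/C=C(\C)C[C@H](OC(C)=O)[C@H]12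
F4 | step 21 | (1S,2S,6S,10S,14S)-C14 acetate C10 alcohol with C6 OTBS | C=C1C(=O)O[C@H]2/C=C(\C)C[C@H](O[Si](C)(C)C(C)(C)C)/C=C(\C)C[C@H](O)/C=C(\C)C[C@H](OC(C)=O)[C@H]12
F5 | step 19 | (2R,6S,10S)-dienyl 2-(bromomethyl)acrylate C14 alcohol | C=C[C@@H](OC(=O)C(=C)CBr)/C=C(\C)C[C@H](O[Si](C)(C)C(C)(C)C)/C=C(\C)C[C@H](O[Si](CC)(CC)CC)/C=C(\C)CCO
F6 | step 19 | (2R,6S,10S)-dienyl 2-(tributylstannylmethyl)acrylate C14 alcohol | C=C[C@@H](OC(=O)C(=C)C[Sn](CCCC)(CCCC)CCCC)/C=C(\C)C[C@H](O[Si](C)(C)C(C)(C)C)/C=C(\C)C[C@H](O[Si](CC)(CC)CC)/C=C(\C)CCO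
F7 | step 13 | (6S,10S)-C2 enal with C6 OTBS, C10 OTES and C14 OPMB | O=C/C=C(\C)C[C@H](O[Si](C)(C)C(C)(C)C)/C=C(\C)C[C@H](O[Si](CC)(CC)CC)/C=C(\C)CCOCc1ccc(OC)cc1
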